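**Plan**
Retrosynthesis cuts, in this order: the O1–C8a aryl ether bond of ring C, the C4 carbonyl (back to a silyl-protected carbinol), the C3–C4 bond (aldol), and on ring A the C4a–CHO, C8–prenyl and C8a–Br bonds.
Forward: ring A is built first from 2,6-dimethoxytoluene by meta C–H borylation/bromination and two ortho-metalations (prenyl, then formyl). Aldol with 4'-methoxyacetophenone then joins ring B and the C2–C3–C4 chain, and ring C is closed last.
Enabling feature: in ring C, O1 is bonded to the aromatic carbon C8a of ring A, which lies between C8 (prenyl) and C4a (chain). This bond can therefore be formed from a C8a bromide while the oxygen keeps its bond to C2.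
Stereochemistry: the single stereocentre C2 (S) comes from Corey–Bakshi–Shibata reduction of the open-chain 4-methoxyphenyl ketone and is carried unchanged through ring closure, oxidation and deprotection. The silyloxy carbon (future C4) is a temporary centre erased by oxidation.

Key step: step 9

Remark: flavanone numbering (O1, C2, C3, C4, C4a, C5–C8, C8a; ring A = fused benzene ring, ring B = 4-methoxyphenyl, ring C = pyranone) is used for all intermediates. The silyloxy/hydroxy carbon that becomes C4 is carried as a mixture of both configurations from step 6 to step 10.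

**Step 1**
Reactants: 1 1,3-dimethoxy-2-methylbenzene (2,6-dimethoxytoluene)
Product: 3 5-bromo-1,3-dimethoxy-2-methylbenzene, via arylboronate 2 (not isolated)
Conditions: [Ir(OMe)(cod)]2 (cat.), 4,4'-di-tert-butyl-2,2'-bipyridine (cat.), B2pin2, THF, 80 °C; evaporate; then CuBr2, MeOH/H2O, 80 °C
Reagents that add atoms: CuBr2, Br[Cu]Br; bis(pinacolato)diboron, CC1(C)OB(OC1(C)C)B1OC(C)(C)C(C)(C)O1 (boron group of 2 only)
Why: Iridium-catalysed C–H borylation is sterically governed and should take the only ring C–H without an ortho substituent (para to methyl, meta to both oxygens), and copper-mediated bromodeboronation then exchanges boron for bromine at that carbon, the methyl ethers being used here because the HBr released would cleave MOM acetals.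

**Step 2**
Reactants: 3 5-bromo-1,3-dimethoxy-2-methylbenzene
Product: 4 5-bromo-2-methylbenzene-1,3-diol
Conditions: BBr3, CH2Cl2, −78 °C to rt; then H2O
Reagents that add atoms: none
Why: Lewis-acid cleavage of aryl methyl ethers with BBr3 should free both phenols and leave the aryl bromide untouched.

**Step 3**
Reactants: 4 5-bromo-2-methylbenzene-1,3-diol
Product: 5 5-bromo-1,3-bis(methoxymethoxy)-2-methylbenzene
Conditions: NaH, MOMCl, DMF, 0 °C to rt
Reagents that add atoms: chloromethyl methyl ether, COCCl
Why: Williamson-type O-alkylation of the bis-phenoxide should install two MOM acetals, which direct the coming ortho-metalations and are removable at the end without touching the ring B methyl ether.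

**Step 4**
Reactants: 5 5-bromo-1,3-bis(methoxymethoxy)-2-methylbenzene; 6 1-bromo-3-methylbut-2-ene (prenyl bromide)
Product: 9 1-bromo-3,5-bis(methoxymethoxy)-4-methyl-2-(3-methylbut-2-enyl)benzene, via aryllithium 7 (not isolated), via arylcopper 8 (not isolated)
Conditions: LiN(iPr)2, THF, −78 °C; CuBr·SMe2, −78 °C; then 6, −78 to 0 °C
Reagents that add atoms: 1-bromo-3-methylbut-2-ene (compound 6), CC(C)=CCBr
Why: Directed ortho-metalation with a lithium amide (deprotonation, not bromine–lithium exchange) should remove one of the two equivalent protons flanked by OMOM and Br, and copper-mediated allylic substitution at the primary carbon of 6 should then give the linear prenyl group.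

**Step 5**
Reactants: 9 1-bromo-3,5-bis(methoxymethoxy)-4-methyl-2-(3-methylbut-2-enyl)benzene
Product: 11 2-bromo-4,6-bis(methoxymethoxy)-5-methyl-3-(3-methylbut-2-enyl)benzaldehyde, via aryllithium 10 (not isolated)
Conditions: LiN(iPr)2, THF, −78 °C; DMF, −78 to −40 °C; then AcOH, H2O
Reagents that add atoms: N,N-dimethylformamide, CN(C)C=O
Why: A second directed ortho-metalation at the last ring C–H (again between OMOM and Br) followed by Bouveault-type formylation with DMF should give the aldehyde, the low temperature holding back aryne formation from the ortho-bromoaryllithium.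

**Step 6**
Reactants: 11 2-bromo-4,6-bis(methoxymethoxy)-5-methyl-3-(3-methylbut-2-enyl)benzaldehyde; 12 4'-methoxyacetophenone
Product: 14 racemic 3-[2-bromo-4,6-bis(methoxymethoxy)-5-methyl-3-(3-methylbut-2-enyl)phenyl]-3-hydroxy-1-(4-methoxyphenyl)propan-1-one, via lithium enolate 13 (not isolated)
Conditions: 12, LiN(iPr)2, THF, −78 °C; then 11, −78 °C; AcOH quench at −78 °C
Reagents that add atoms: 4'-methoxyacetophenone (compound 12), COc1ccc(C(C)=O)cc1
Why: Directed aldol addition of the preformed lithium enolate to the non-enolisable aldehyde with a cold acidic quench should give the β-hydroxy ketone without retro-aldol or dehydration, its carbinol centre being formed racemic and destroyed later.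

**Step 7**
Reactants: 14 racemic 3-aryl-3-hydroxy-1-(4-methoxyphenyl)propan-1-one (aryl as in 11)
Product: 15 racemic 3-[2-bromo-4,6-bis(methoxymethoxy)-5-methyl-3-(3-methylbut-2-enyl)phenyl]-3-(tert-butyldimethylsilyloxy)-1-(4-methoxyphenyl)propan-1-one
Conditions: TBSOTf, 2,6-lutidine, CH2Cl2, −78 to 0 °C
Reagents that add atoms: tert-butyldimethylsilyl trifluoromethanesulfonate, CC(C)(C)[Si](C)(C)OS(=O)(=O)C(F)(F)F
Why: O-silylation with a silyl triflate and a hindered pyridine base should cap the congested benzylic hydroxyl, blocking retro-aldol cleavage and β-elimination in the basic steps that follow.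

**Step 8**
Reactants: 15 racemic silyloxy ketone
Product: 16 (1S)-3-[2-bromo-4,6-bis(methoxymethoxy)-5-methyl-3-(3-methylbut-2-enyl)phenyl]-3-(tert-butyldimethylsilyloxy)-1-(4-methoxyphenyl)propan-1-ol (both configurations at C3)
Conditions: (R)-2-methyl-CBS-oxazaborolidine (cat.), catecholborane, toluene, −78 to −40 °C; then MeOH, aq. NaHCO3
Reagents that add atoms: none
Why: In this Corey–Bakshi–Shibata reduction the (R)-oxazaborolidine should bind the ketone with the 4-methoxyphenyl group as the large substituent and deliver hydride to the face giving the (S)-carbinol under catalyst control for both epimers, catecholborane being chosen because it should not hydroborate the prenyl alkene at low temperature.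

**Step 9**
Reactants: 16 (1S)-bromo carbinol
Product: 17 (2S)-4-(tert-butyldimethylsilyloxy)-5,7-bis(methoxymethoxy)-2-(4-methoxyphenyl)-6-methyl-8-(3-methylbut-2-enyl)chromane (both configurations at C4)
Conditions: Pd(OAc)2 (cat.), 2-(di-tert-butylphosphino)-1,1'-binaphthyl (cat.), Cs2CO3, toluene, 80 °C
Reagents that add atoms: none
Why: Zerovalent palladium generated in situ from Pd(OAc)2 and the bulky dialkylbiarylphosphine should insert into the C8a–Br bond, carbonate-assisted exchange of bromide for the C2 alkoxide should give a seven-membered palladacycle, and C–O reductive elimination then forms O1–C8a. The closest known reaction type is the Buchwald–Hartwig-type intramolecular etherification of aryl bromides by secondary alcohols, which is established for chromans. Ring C closes as the six-membered ring O1–C2–C3–C4–C4a–C8a, in a 6-exo sense at the arene carbon, by contraction of the seven-membered metallacycle during reductive elimination. No stereocentre is created: C2 keeps its (S) configuration because only its O–H bond reacts and no bond to that carbon is made or broken, and the silyloxy carbon stays an epimer mixture. The selectivity needed is reductive elimination over β-hydride elimination of the palladium alkoxide, which the bulky electron-rich monophosphine and the intramolecular setting should secure, while the site of etherification is fixed by the bromine placed at C8a between C8 and C4a. The silyl ether at C4 keeps retro-aldol cleavage and β-elimination from competing under Cs2CO3.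

**Step 10**
Reactants: 17 (2S)-4-silyloxychromane
Product: 18 (2S)-5,7-bis(methoxymethoxy)-2-(4-methoxyphenyl)-6-methyl-8-(3-methylbut-2-enyl)chroman-4-ol (both configurations at C4)
Conditions: Bu4NF, THF, 0 °C to rt
Reagents that add atoms: none
Why: Fluoride-induced desilylation should free the C4 hydroxyl, the MOM ethers, the aryl ether and the alkene being inert to Bu4NF.

**Step 11**
Reactants: 18 (2S)-chroman-4-ol
Product: 19 (2S)-5,7-bis(methoxymethoxy)-2-(4-methoxyphenyl)-6-methyl-8-(3-methylbut-2-enyl)chroman-4-one
Conditions: Dess–Martin periodinane, CH2Cl2, rt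
Reagents that add atoms: none
Why: Dess–Martin oxidation of the secondary benzylic alcohol should convert both C4 epimers into one chromanone without any base that could open the flavanone to its chalcone and scramble C2.

**Step 12**
Reactants: 19 (2S)-bis-MOM flavanone
Product: 20 (2S)-5,7-dihydroxy-2-(4-methoxyphenyl)-6-methyl-8-(3-methylbut-2-enyl)chroman-4-one (target, CNP0252391.1)
Conditions: HCl (3 M aq.), MeOH, 40 °C
Reagents that add atoms: none
Why: Acid-catalysed acetal methanolysis should release the C5 and C7 phenols, the dilute acid and moderate temperature sparing the prenyl alkene, the ring B methyl ether and the C2–O1 bond so that the (S) configuration is kept.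

**Compound list**
1 | 1,3-dimethoxy-2-methylbenzene (2,6-dimethoxytoluene) | COc1cccc(OC)c1C | starting material
2 | 2-(3,5-dimethoxy-4-methylphenyl)-4,4,5,5-tetramethyl-1,3,2-dioxaborolane | COc1cc(B2OC(C)(C)C(C)(C)O2)cc(OC)c1C | intermediate (not isolated)
3 | 5-bromo-1,3-dimethoxy-2-methylbenzene | COc1cc(Br)cc(OC)c1C | intermediate
4 | 5-bromo-2-methylbenzene-1,3-diol | Cc1c(O)cc(Br)cc1O | intermediate
5 | 5-bromo-1,3-bis(methoxymethoxy)-2-methylbenzene | COCOc1cc(Br)cc(OCOC)c1C | intermediate
6 | 1-bromo-3-methylbut-2-ene (prenyl bromide) | CC(C)=CCBr | starting material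
7 | [6-bromo-2,4-bis(methoxymethoxy)-3-methylphenyl]lithium | [Li]c1c(Br)cc(OCOC)c(C)c1OCOC | intermediate (not isolated)
8 | [6-bromo-2,4-bis(methoxymethoxy)-3-methylphenyl]copper | [Cu]c1c(Br)cc(OCOC)c(C)c1OCOC | intermediate (not isolated)
9 | 1-bromo-3,5-bis(methoxymethoxy)-4-methyl-2-(3-methylbut-2-enyl)benzene | COCOc1cc(Br)c(CC=C(C)C)c(OCOC)c1C | intermediate
10 | [2-bromo-4,6-bis(methoxymethoxy)-5-methyl-3-(3-methylbut-2-enyl)phenyl]lithium | [Li]c1c(Br)c(CC=C(C)C)c(OCOC)c(C)c1OCOC | intermediate (not isolated)
11 | 2-bromo-4,6-bis(methoxymethoxy)-5-methyl-3-(3-methylbut-2-enyl)benzaldehyde | O=Cc1c(Br)c(CC=C(C)C)c(OCOC)c(C)c1OCOC | intermediate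
12 | 4'-methoxyacetophenone | COc1ccc(C(C)=O)cc1 | starting material
13 | lithium 1-(4-methoxyphenyl)ethenolate | [Li]OC(=C)c1ccc(OC)cc1 | intermediate (not isolated)
14 | racemic 3-[2-bromo-4,6-bis(methoxymethoxy)-5-methyl-3-(3-methylbut-2-enyl)phenyl]-3-hydroxy-1-(4-methoxyphenyl)propan-1-one | COc1ccc(C(=O)CC(O)c2c(Br)c(CC=C(C)C)c(OCOC)c(C)c2OCOC)cc1 | intermediate
15 | racemic 3-[2-bromo-4,6-bis(methoxymethoxy)-5-methyl-3-(3-methylbut-2-enyl)phenyl]-3-(tert-butyldimethylsilyloxy)-1-(4-methoxyphenyl)propan-1-one | COc1ccc(C(=O)CC(O[Si](C)(C)C(C)(C)C)c2c(Br)c(CC=C(C)C)c(OCOC)c(C)c2OCOC)cc1 | intermediate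
16 | (1S)-3-[2-bromo-4,6-bis(methoxymethoxy)-5-methyl-3-(3-methylbut-2-enyl)phenyl]-3-(tert-butyldimethylsilyloxy)-1-(4-methoxyphenyl)propan-1-ol, both configurations at C3 | COc1ccc([C@@H](O)CC(O[Si](C)(C)C(C)(C)C)c2c(Br)c(CC=C(C)C)c(OCOC)c(C)c2OCOC)cc1 | intermediate
17 | (2S)-4-(tert-butyldimethylsilyloxy)-5,7-bis(methoxymethoxy)-2-(4-methoxyphenyl)-6-methyl-8-(3-methylbut-2-enyl)chromane, both configurations at C4 | COc1ccc([C@@H]2CC(O[Si](C)(C)C(C)(C)C)c3c(OCOC)c(C)c(OCOC)c(CC=C(C)C)c3O2)cc1 | intermediate
18 | (2S)-5,7-bis(methoxymethoxy)-2-(4-methoxyphenyl)-6-methyl-8-(3-methylbut-2-enyl)chroman-4-ol, both configurations at C4 | COc1ccc([C@@H]2CC(O)c3c(OCOC)c(C)c(OCOC)c(CC=C(C)C)c3O2)cc1 | intermediate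
19 | (2S)-5,7-bis(methoxymethoxy)-2-(4-methoxyphenyl)-6-methyl-8-(3-methylbut-2-enyl)chroman-4-one | COc1ccc([C@@H]2CC(=O)c3c(OCOC)c(C)c(OCOC)c(CC=C(C)C)c3O2)cc1 | intermediate
20 | (2S)-5,7-dihydroxy-2-(4-methoxyphenyl)-6-methyl-8-(3-methylbut-2-enyl)chroman-4-one | COc1ccc([C@@H]2CC(=O)c3c(O)c(C)c(O)c(CC=C(C)C)c3O2)cc1 | target

**Step count**
Total: 12 steps. Longest linear sequence: 12 steps (1 to 20); compounds 6 and 12 enter as purchased materials.

**Steps most likely to fail**

Step 9. The palladium alkoxide of the benzylic carbinol may undergo β-hydride elimination (giving the ketone and the debrominated arene), oxidative addition at the doubly flanked, electron-rich bromide may stall, or the silyl group may shift from the C4 oxygen to the C2 alkoxide under base. The fallback closes ring C at O1–C2 by Mitsunobu displacement instead, at the price of relying on clean inversion at the 4-methoxybenzylic carbon. It sets out from ketone 15 and returns at chromane 17.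
- Reduction of 15 with (S)-2-methyl-CBS-oxazaborolidine and catecholborane should give (1R)-3-[2-bromo-4,6-bis(methoxymethoxy)-5-methyl-3-(3-methylbut-2-enyl)phenyl]-3-(tert-butyldimethylsilyloxy)-1-(4-methoxyphenyl)propan-1-ol F1.
- Deprotonation of the hydroxyl with MeLi, bromine–lithium exchange with t-BuLi at −78 °C and trapping with B(OMe)3 should give, after hydrolysis, [2-[(3R)-1-(tert-butyldimethylsilyloxy)-3-hydroxy-3-(4-methoxyphenyl)propyl]-3,5-bis(methoxymethoxy)-4-methyl-6-(3-methylbut-2-enyl)phenyl]boronic acid F2, which is not isolated.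
- Oxidation of F2 in the same flask with NaOH/H2O2 should give 2-[(3R)-1-(tert-butyldimethylsilyloxy)-3-hydroxy-3-(4-methoxyphenyl)propyl]-3,5-bis(methoxymethoxy)-4-methyl-6-(3-methylbut-2-enyl)phenol F3.
- Mitsunobu cyclisation of F3 (PPh3, diisopropyl azodicarboxylate, THF, 0 °C) should form the O1–C2 bond with inversion and deliver the (2S)-chromane 17.

Step 4. The ortho-bromoaryllithium may lose LiBr to an aryne before transmetalation, or the arylcopper may attack the tertiary end of the allyl system and give the transposed isomer. The fallback installs the prenyl group by electrophilic aromatic substitution at the diol stage. It sets out from diol 4 and returns at compound 9.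
- Treatment of 4 with 2-methylbut-3-en-2-ol and BF3·OEt2 in dioxane at rt should alkylate one of the two equivalent open positions (each ortho to one hydroxyl and para to the other), giving 5-bromo-2-methyl-4-(3-methylbut-2-enyl)benzene-1,3-diol F4.
- Bis-protection of F4 with NaH and MOMCl as in step 3 should give 9.

Step 8. Facial selectivity may erode because the branched silyloxy-bearing chain competes with the electron-rich aryl group for the large-substituent site of the oxazaborolidine, because one C3 epimer is mismatched, or because uncatalysed borane reduction intervenes. The fallback replaces borane reduction by a different reaction class, Noyori–Ikariya asymmetric transfer hydrogenation. It sets out from ketone 15 and returns at carbinol 16, with no new compound.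
- RuCl[(S,S)-TsDPEN](p-cymene) with HCO2H/Et3N at rt to 40 °C should deliver hydride through the metal–ligand bifunctional transition state, in which the aryl ring is placed by a C–H/π contact with the arene ligand.
- This gives the (S)-carbinol and tolerates the alkene and the aryl bromide.

**Further compounds**
F1 | step 9 | (1R)-3-[2-bromo-4,6-bis(methoxymethoxy)-5-methyl-3-(3-methylbut-2-enyl)phenyl]-3-(tert-butyldimethylsilyloxy)-1-(4-methoxyphenyl)propan-1-ol | COc1ccc([C@H](O)CC(O[Si](C)(C)C(C)(C)C)c2c(Br)c(CC=C(C)C)c(OCOC)c(C)c2OCOC)cc1
F2 | step 9 | [2-[(3R)-1-(tert-butyldimethylsilyloxy)-3-hydroxy-3-(4-methoxyphenyl)propyl]-3,5-bis(methoxymethoxy)-4-methyl-6-(3-methylbut-2-enyl)phenyl]boronic acid | COc1ccc([C@H](O)CC(O[Si](C)(C)C(C)(C)C)c2c(B(O)O)c(CC=C(C)C)c(OCOC)c(C)c2OCOC)cc1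
F3 | step 9 | 2-[(3R)-1-(tert-butyldimethylsilyloxy)-3-hydroxy-3-(4-methoxyphenyl)propyl]-3,5-bis(methoxymethoxy)-4-methyl-6-(3-methylbut-2-enyl)phenol | COc1ccc([C@H](O)CC(O[Si](C)(C)C(C)(C)C)c2c(O)c(CC=C(C)C)c(OCOC)c(C)c2OCOC)cc1
F4 | step 4 | 5-bromo-2-methyl-4-(3-methylbut-2-enyl)benzene-1,3-diol | Cc1c(O)cc(Br)c(CC=C(C)C)c1O
F0 | step 8 | none | none
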